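**Conventions and assumption**

- The azulene locants of the target (C1, C2, C3, C3a, C4–C8, C8a) are used for the same carbon atoms in every intermediate. In the carvone-derived six-membered ring: carbonyl carbon = C3, ring CH2 = C3a, isopropyl-bearing carbon = C4, allylic CH2 = C5, =CH = C6, methyl-bearing carbon = C7.
- β is the face of H-8a, α the face of the C4 isopropyl group. Cycloheptene intermediates keep the ring locants of acid 18 in their names.
- Assumption: 3-[(4-methoxybenzyl)oxy]propan-1-ol (10) is bought as such.

## Analysis of the target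

CNP0106636.1 is a trans-fused hydroazulene. A cyclopentane ring (C1, C2, C3, C3a, C8a) carries a 1,2-epoxide with a methyl group on C2. It is fused to a cycloheptane ring (C3a, C4–C8, C8a) that carries an isopropyl group on C4, the isovanillate ester oxygen on C5 and a methyl carbinol at C7. There are seven stereocentres (C1, C2, C3a, C4, C5, C7, C8a). H-3a and H-8a are trans; the isopropyl group, the C5 ester oxygen, the C7 hydroxyl, the epoxide oxygen and H-3a are all α, while H-8a and the methyl groups on C2 and C7 are β. C8a, C3a, C4 and C5 are contiguous, C7 is 1,3 to C5, and the epoxide lies on the face of the five-membered ring that C8 shields at the allylic position C8a. The sensitive functions are the trisubstituted epoxide (acid, Lewis acid), the tertiary alcohol (elimination) and the aryl ester with its free phenol (base, acyl transfer), so they must be introduced late. The difficulty is a seven-membered ring with four stereocentres and no rigid template, a trans ring fusion, and an epoxide on the more hindered face. The strategy rests on the segment C3a–C4–C5–C6–C7: it is the C6–C5–C4–C3–C2 segment of (R)-carvone, whose carbonyl carbon becomes C3. An oxygen insertion next to that carbonyl and a [3,3] shift of the resulting alkenyl lactone recut the six-membered ring into the seven-membered carbocycle and relay the chirality of C4, through C7, to C8a.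

## Retrosynthetic reasoning

**Phenol, epoxide and ester (37 ⇒ 36 ⇒ 35 ⇒ 30 + 33).** The last bond changes fall on the most fragile functions. The phenol is released last from silyl ether 36. The C1–O and C2–O bonds are cut next, back to alkene 35. The α face of C1=C2 is the hindered one, so the oxygen must be delivered by a group already on that face, and the tertiary C7 hydroxyl of 35 is such a group. The C5–O acyl bond is cut before that, giving diol 30 and protected acid 33 (from isovanillic acid 31). The ester cannot be made earlier because the C7 alcohol is installed with a hydride reagent. The forward acylation only has to tell a secondary from a tertiary alcohol.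

**C7 carbinol (30 ⇒ 29 ⇒ 28 ⇒ 27).** The C7–O and C8–H bonds are traced to α-epoxide 29, and this to the C7=C8 alkene of dienol 28, freed from silyl ether 27. That alkene is what the sigmatropic step leaves behind, so its hydration returns the oxygen that C7 loses there. Cutting here, rather than adding a methyl nucleophile to a C7 ketone, lets the homoallylic C5 hydroxyl decide both which ring alkene reacts and on which face.

**Five-membered ring (27 ⇒ 26 ⇒ 25 ⇒ 24 ⇒ 23 ⇒ 22 ⇒ 21 ⇒ 20).** The C1=C2 bond is cut by an olefin-metathesis transform to triene 26. A trisubstituted cyclopentene is the ring metathesis closes most readily, the catalyst tolerates every group present, and the alkene position is fixed by where the two arms end. A reductive coupling of a C1 aldehyde with a C2 methyl ketone would form the same bond, but it passes through an aldol-prone 1,5-dicarbonyl compound. The vinyl arm on C8a comes from the oxygenated carbon C1 (alcohol 24, aldehyde 25). The 2-methylallyl arm on C3a comes from the carboxyl carbon C3 (ester 20, alcohol 21, iodide 22, coupling product 23). Aldehyde 25 is β,γ-unsaturated, so its methylenation has to be non-basic.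

**Ring fusion (20 ⇒ 19 ⇒ 18).** C3a is α to the carboxyl group, so its configuration is a thermodynamic matter. Ester 20, with the ester trans to both neighbours, is traced to its all-cis epimer 19 and to acid 18. The sigmatropic step therefore needs to be judged only by what it does at C8a.

**Seven-membered ring (18 ⇒ 17 ⇒ 16 ⇒ 15), the key disconnection.** The C3a–C8a bond is cut and the C7–O bond re-formed. This turns cycloheptene acid 18, through silyl ester 17 and ketene acetal 16, into the alkenyl ε-lactone 15. This bond carries the only [3,3] retron in the ring (the γ,δ-unsaturated acid C3–C3a–C8a–C8=C7). The cut replaces a hard problem, a cycloheptane stereocentre at C8a, with an easy one, a tertiary C7–O stereocentre on a lactone. The forward reaction must enolise the lactone, trap the enolate on oxygen and pass through a boat transition state; it forms the carbocycle, the C7=C8 alkene and C8a in one operation.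

**Lactone (15 ⇒ 14 ⇒ 13).** The (E)-alkene of 15 is traced to the secondary alcohol of hydroxy lactone 14; dehydration can only occur away from the fully substituted C7. The C7–O bond of the lactone is traced to the C7–C3 bond of cyclohexanone 13 by an oxygen-insertion transform. Running the insertion before the dehydration removes any competition between ketone and alkene for the peracid.

**Quaternary C7 (13 ⇒ 12 ⇒ 9 + 11).** The C7–C8 bond is cut by an aldol transform into enolate 12 and aldehyde 11 (from alcohol 10). Direct alkenylation of an enolate is not available, whereas aldol addition followed by dehydration is, and the three-carbon aldehyde already carries C1 as a protected alcohol. Enolate 12 is traced to enone 9, so that it forms regiospecifically by conjugate hydride addition. The forward step must add on the face opposite the isopropyl group. A C5 silyloxy group cis to the isopropyl group, and therefore axial, enforces this, which is why the C5 oxygen is installed before C7 is made quaternary.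

**Oxygen at C5 and the chiral pool (9 ⇒ 8 ⇒ 7 ⇒ 6 ⇒ 5 ⇒ 4 ⇒ 3 ⇒ 2 ⇒ 1).** Enone 9 is a carvotanacetone with an extra oxygen at the γ-carbon. That oxygen enters as a ketone (5) by allylic oxidation and is reduced to the cis alcohol (6). This requires the original carbonyl to be parked as the pivalate of the cis alcohol (3, 4) and restored afterwards (7, 8, 9). The parked carbinol also provides a second stereocentre while C4 is α to a ketone. Carvotanacetone 2 comes from (R)-carvone 1 by saturating the isopropenyl group. A shorter path, alkylating the extended enolate of 2 and hydroborating the resulting ring alkene, was not taken: it offers only 1,4-induction at C7 and cannot hydroborate the ring alkene beside a side-chain alkene.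

## Alternatives that were turned down

Alternative 1: (4+3) cycloaddition of an oxyallyl cation onto a cyclopentenyl silyloxydiene.
- Disconnection: C3a–C4 and C6–C7 are cut together. The C4–C5–C6 unit is the 2-oxyallyl cation derived from chloroketone A1, which is 1-chloro-4-methylpentan-2-one. The C3a–C8a–C8–C7 unit is silyloxydiene A2, which is 7-[2-(triethylsilyloxy)prop-1-enyl]-1,4-dioxaspiro[4.4]non-7-ene; diene A2 already holds the five-membered ring, with C2 masked as a ketal.
- Forward key step: Et3N and LiClO4 ionise A1, and the cation adds across the termini of diene A2 to give the bicyclic ketone A3, with the C5 carbonyl, the C7 silyloxy centre and a C8=C8a alkene.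
- For: two C–C bonds and the seven-membered ring in one step from two small fragments, with the five-membered ring and both ring oxygens already present. On steps to the bicyclic skeleton it is clearly stronger than the chosen route.
- Against:
  - Both A1 and A2 are achiral, so C3a, C4 and C7 of A3 are formed with nothing in the substrates to set absolute configuration.
  - The relative configuration depends on compact versus extended approach and on which terminus of the unsymmetrical cation meets the ring terminus of A2; the required union joins the isopropyl-bearing terminus to a ring carbon.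
  - C7 must be formed as a fully substituted carbon, so a stepwise path ending in open-chain products is likely.
  - After the key step the C8=C8a alkene of A3 must be reduced to a trans ring fusion, and the symmetric C2 ketone must become an alkene between C1 and C2 rather than C2 and C3, with no bias.
- Comparison: the chosen route is longer, but it takes C4 from the chiral pool, relays it to every other centre, and fixes the C1=C2 position by construction.

Alternative 2: allenic Pauson–Khand reaction.
- Disconnection: C8a–C3a, C1–C2 and C2–C3 are cut together, back to the acyclic allenyne A4, which is 4-(tert-butyldimethylsilyloxy)-6-methyl-3-(propan-2-yl)-6-(triethylsilyloxy)nona-1,2-dien-8-yne.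
- Forward key step: [Rh(CO)2Cl]2 under CO joins the alkyne of A4, its distal allene double bond and CO to give the bicyclic dienone A5, closing both rings at once.
- For: the distal-bond selectivity of monovalent rhodium for seven-membered ring formation is well founded, and C5 and C7 carry their oxygens from the start. In ring-forming economy it is stronger than the chosen route.
- Against:
  - A5 is flat where the target is richest: C3a, C4 and C8a are all sp2.
  - The tetrasubstituted C3a=C4 alkene would have to take up hydrogen on opposite faces (H-3a α, H-4 β), which a syn hydrogenation cannot do.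
  - The trans ring fusion has no control element.
  - The C2 ketone must be converted into a methyl-bearing epoxide carbon with the C3 methylene kept.
  - A4 itself needs an independent asymmetric synthesis of its 1,3-related secondary and tertiary silyloxy centres.
- Comparison: the chosen route spends more steps before ring formation, but every ring-fusion stereocentre is then set by chirality transfer or thermodynamic equilibration rather than left to late reductions.

Alternative 3: intramolecular carbonyl-ene closure.
- Disconnection: only C5–C6 is cut, back to the cyclopentene aldehyde A6, which is 3-methyl-2-[4-methyl-2-(2-methylprop-2-enyl)cyclopent-3-en-1-yl]butanal.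
- Forward key step: Me2AlCl activates the aldehyde of A6; the terminal carbon of the 2-methylallyl group bonds to C5 and a methyl hydrogen is transferred, giving the bicyclic alcohol A7 with an exocyclic methylene on C7.
- For: the five-membered ring, its alkene and the C3a, C4, C8a centres exist before the closure; the C5 hydroxyl is formed directly; and A7 is only a hydration, an acylation and an epoxidation from the target. Its endgame is as short as or shorter than the chosen one.
- Against:
  - The whole stereochemical problem is moved into A6: three contiguous centres on a cyclopentene with no obvious chiral-pool source.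
  - C4 is α to the aldehyde and can epimerise under the Lewis acid.
  - The C5 configuration depends on the conformation of a forming seven-membered ring.
  - The nucleophilic C1=C2 alkene can compete in a Prins closure.
- Comparison: the chosen route pays with a longer sequence but derives C4 from (R)-carvone and builds the other centres on it.

Key step: step 13

## Route

Step 1
Reactants: 1 (R)-carvone
Product: 2 (R)-carvotanacetone [(5R)-2-methyl-5-(propan-2-yl)cyclohex-2-en-1-one]
Conditions: H2 (1 atm), RhCl(PPh3)3 (cat.), benzene, rt
Reagents that add atoms: none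
Why: Chemoselective homogeneous hydrogenation: RhCl(PPh3)3 reduces the unhindered 1,1-disubstituted alkene and leaves the conjugated trisubstituted ring alkene; the C4 stereocentre of the chiral pool is carried over unchanged.

Step 2
Reactants: 2 (R)-carvotanacetone
Product: 3 (1R,5R)-2-methyl-5-(propan-2-yl)cyclohex-2-en-1-ol (OH cis to isopropyl)
Conditions: NaBH4, CeCl3·7H2O, MeOH, −78 → 0 °C
Reagents that add atoms: none
Why: Luche 1,2-reduction; hydride adds axially to the half-chair with equatorial isopropyl and should give the pseudo-equatorial alcohol cis to the isopropyl group. This C3 carbinol is a temporary second stereocentre, so that later enolisation at C4 could not racemise the material unnoticed.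

Step 3
Reactants: 3 cis-allylic alcohol
Product: 4 (1R,5R)-2-methyl-5-(propan-2-yl)cyclohex-2-en-1-yl 2,2-dimethylpropanoate
Conditions: t-BuCOCl, pyridine, DMAP (cat.), CH2Cl2, 0 °C → rt
Reagents that add atoms: pivaloyl chloride CC(C)(C)C(=O)Cl
Why: DMAP-catalysed acylation of the allylic alcohol; the pivalate lowers the reactivity of the C3 carbinol C–H towards the oxidant of step 4 and is inert to the hindered borohydride of step 5.

Step 4
Reactants: 4 allylic pivalate
Product: 5 (1R,5R)-2-methyl-4-oxo-5-(propan-2-yl)cyclohex-2-en-1-yl 2,2-dimethylpropanoate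
Conditions: CrO3, 3,5-dimethylpyrazole, CH2Cl2, −20 °C
Reagents that add atoms: chromium trioxide O=[Cr](=O)=O
Why: Allylic oxidation of a trisubstituted cyclohexene to the enone by the CrO3–3,5-dimethylpyrazole complex; C5 is the only allylic ring methylene and the acyloxy-bearing carbon is deactivated, so the carbonyl should appear at C5 next to C4.

Step 5
Reactants: 5 keto pivalate
Product: 6 (1R,4S,5R)-4-hydroxy-2-methyl-5-(propan-2-yl)cyclohex-2-en-1-yl 2,2-dimethylpropanoate (new OH cis to isopropyl)
Conditions: LiBH(s-Bu)3, THF, −78 °C; H2O
Reagents that add atoms: none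
Why: 1,2-Reduction of a β,β-disubstituted enone, for which conjugate addition is blocked; the bulky trialkylborohydride approaches from the equatorial direction, as with 2-alkylcyclohexanones, and should give the alcohol cis to the neighbouring equatorial isopropyl group, which sets C5 (oxygen α).

Step 6
Reactants: 6 allylic alcohol
Product: 7 (1R,4S,5R)-4-[(tert-butyldimethylsilyl)oxy]-2-methyl-5-(propan-2-yl)cyclohex-2-en-1-yl 2,2-dimethylpropanoate
Conditions: t-BuMe2SiOSO2CF3, 2,6-lutidine, CH2Cl2, −78 → 0 °C
Reagents that add atoms: tert-butyldimethylsilyl trifluoromethanesulfonate CC(C)(C)[Si](C)(C)OS(=O)(=O)C(F)(F)F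
Why: Silylation of a hindered secondary allylic alcohol with a silyl triflate and a hindered base; the pivalate is untouched.

Step 7
Reactants: 7 silyl ether pivalate
Product: 8 (1R,4S,5R)-4-[(tert-butyldimethylsilyl)oxy]-2-methyl-5-(propan-2-yl)cyclohex-2-en-1-ol
Conditions: i-Bu2AlH, CH2Cl2, −78 °C
Reagents that add atoms: none
Why: Reductive cleavage of the pivalate ester by the aluminium hydride at low temperature; the silyl ether and the alkene are inert.

Step 8
Reactants: 8 allylic alcohol
Product: 9 (4S,5R)-4-[(tert-butyldimethylsilyl)oxy]-2-methyl-5-(propan-2-yl)cyclohex-2-en-1-one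
Conditions: Dess–Martin periodinane, NaHCO3, CH2Cl2, rt
Reagents that add atoms: none
Why: Dess–Martin oxidation of the allylic alcohol restores the C3 carbonyl with the C5 silyloxy group in place; the conditions are neutral, so the γ-silyloxy enone should not eliminate.

Step 9
Reactants: 10 3-[(4-methoxybenzyl)oxy]propan-1-ol
Product: 11 3-[(4-methoxybenzyl)oxy]propanal
Conditions: Dess–Martin periodinane, NaHCO3, CH2Cl2, 0 °C → rt
Reagents that add atoms: none
Why: Dess–Martin oxidation of a primary alcohol to the aldehyde, which is used at once because β-alkoxy aldehydes lose alkoxide on standing with base.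

Step 10
Reactants: 9 γ-silyloxy enone; 11 3-[(4-methoxybenzyl)oxy]propanal
Product: 13 4-(tert-butyldimethylsilyloxy)-2-{1-hydroxy-3-[(4-methoxybenzyl)oxy]propyl}-5-isopropyl-2-methylcyclohexan-1-one (hydroxyalkyl arm trans to silyloxy and isopropyl; both carbinol epimers), via lithium enolate 12 (not isolated)
Conditions: LiBH(s-Bu)3, THF, −78 °C; then 11, −78 °C; AcOH quench
Reagents that add atoms: none
Why: Reductive aldol reaction: conjugate hydride addition to the β-unsubstituted, α-methyl enone gives the tetrasubstituted lithium enolate 12 regiospecifically, and its aldol addition to 11 creates the quaternary C7. The C5 silyloxy group is axial beside the equatorial isopropyl group and blocks the α face of the enolate by a 1,3-diaxial interaction, so the aldehyde should add from the β face, trans to both groups; the carbinol configuration is removed in step 12.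

Step 11
Reactants: 13 β-hydroxy ketone
Product: 14 5-(tert-butyldimethylsilyloxy)-7-{1-hydroxy-3-[(4-methoxybenzyl)oxy]propyl}-4-isopropyl-7-methyloxepan-2-one
Conditions: m-CPBA, NaHCO3, CH2Cl2, 0 °C → rt
Reagents that add atoms: 3-chloroperoxybenzoic acid OOC(=O)c1cccc(Cl)c1
Why: Baeyer–Villiger oxidation; the quaternary C7 migrates in preference to the methylene C3a and with retention, so oxygen is inserted between C3 and C7 and the C7 configuration is kept. The oxidation is run before the side-chain alkene exists, so no epoxidation can compete.

Step 12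
Reactants: 14 hydroxy lactone
Product: 15 5-(tert-butyldimethylsilyloxy)-4-isopropyl-7-[(E)-3-(4-methoxybenzyloxy)prop-1-enyl]-7-methyloxepan-2-one
Conditions: MeO2CN(−)SO2N(+)Et3 (Burgess reagent), toluene, 60 °C
Reagents that add atoms: none
Why: Burgess dehydration (syn elimination of the sulfamate ester); C7 bears no hydrogen, so the alkene can only form towards the methylene group, and the transition state with the lactone ring and the CH2OPMB group anti should give the (E)-alkene.

Step 13
Reactants: 15 alkenyl ε-lactone
Product: 18 6-(tert-butyldimethylsilyloxy)-7-isopropyl-2-[(4-methoxybenzyloxy)methyl]-4-methylcyclohept-3-ene-1-carboxylic acid (CO2H on C3a cis to the C8a arm; H-3a and H-8a both β), via silyl ketene acetal 16 (not isolated), via trimethylsilyl ester 17 (not isolated)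
Conditions: KN(SiMe3)2, Me3SiCl/Et3N, THF, −78 °C; then toluene, 110 °C; then aq. citric acid
Reagents that add atoms: none
Why: Ireland–Claisen rearrangement of a lactone silyl ketene acetal, the variant known for ω-alkenyl lactones: KN(SiMe3)2 removes a C3a proton and Me3SiCl traps the enolate on oxygen to give 16, whose ring holds O1 and C4 cis on the ketene acetal. On heating, the C3a=C(OSi)–O1–C7–C8=C8a array undergoes a concerted suprafacial [3,3] shift in which C3a bonds to C8a as C7–O1 breaks; the tether C4–C5–C6 spans the two fragments, so only a boat transition state can be reached. The seven-membered carbocycle is closed by the sigmatropic C3a–C8a bond itself: O1 and the carbonyl carbon leave the ring, C8 and C8a enter it, and the new C7=C8 bond is necessarily cis in the ring. C8a is set by chirality transfer from C7: the ring requires C6 to end cis to C8a on the new alkene, which leaves one rotamer of the (E)-alkenyl group, and bond formation on the face from which O1 departs should then give H-8a β. C3a is set by the boat, which places the carboxyl group cis to the C8a arm; this enolisable centre is corrected in step 14. There is no regiochemical alternative, since C3a is the only enolisable position and C8a the only alkene carbon within reach. The step needs O- over C-silylation and rearrangement over ionisation of the tertiary allylic C–O bond; silylation in situ at −78 °C and a non-polar solvent for the thermal stage favour both. Aqueous acid cleaves silyl ester 17 to acid 18.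

Step 14
Reactants: 18 cis acid
Product: 20 methyl 6-(tert-butyldimethylsilyloxy)-7-isopropyl-2-[(4-methoxybenzyloxy)methyl]-4-methylcyclohept-3-ene-1-carboxylate (ester trans to both neighbours; H-3a α and H-8a β), via cis methyl ester 19 (not isolated)
Conditions: MeI, K2CO3, DMF, rt; then NaOMe, MeOH, 60 °C
Reagents that add atoms: iodomethane CI
Why: O-Alkylation of the carboxylate gives the cis ester 19, and methoxide then equilibrates the enolisable C3a centre (ester enolate epimerisation). In 19 the ester is cis to both the C4 isopropyl group and the C8a arm, so the equilibrium should lie far on the side of 20, with H-3a trans to H-8a.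

Step 15
Reactants: 20 trans ester
Product: 21 {6-(tert-butyldimethylsilyloxy)-7-isopropyl-2-[(4-methoxybenzyloxy)methyl]-4-methylcyclohept-3-en-1-yl}methanol
Conditions: LiAlH4, THF, 0 °C
Reagents that add atoms: none
Why: Hydride reduction of the ester to the primary alcohol; the silyl ether, the PMB ether and the trisubstituted alkene are inert to LiAlH4.

Step 16
Reactants: 21 primary alcohol
Product: 22 6-(tert-butyldimethylsilyloxy)-1-(iodomethyl)-7-isopropyl-2-[(4-methoxybenzyloxy)methyl]-4-methylcyclohept-3-ene
Conditions: I2, PPh3, imidazole, CH2Cl2, 0 °C → rt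
Reagents that add atoms: iodine II
Why: Appel-type iodination of a primary alcohol by SN2 displacement of the alkoxyphosphonium ion; no stereocentre is involved.

Step 17
Reactants: 22 primary iodide
Product: 23 6-(tert-butyldimethylsilyloxy)-7-isopropyl-2-[(4-methoxybenzyloxy)methyl]-4-methyl-1-(2-methylprop-2-enyl)cyclohept-3-ene
Conditions: CH2=C(CH3)MgBr, CuI (10 mol %), THF, −30 °C → rt
Reagents that add atoms: isopropenylmagnesium bromide CC(=C)[Mg]Br
Why: Copper-catalysed cross-coupling of an alkenyl Grignard reagent with a primary alkyl iodide installs C2 with its methyl group as a 2-methylallyl arm; C3 stays a methylene group, which fixes the later ring alkene between C1 and C2.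

Step 18
Reactants: 23 PMB ether
Product: 24 [6-(tert-butyldimethylsilyloxy)-7-isopropyl-4-methyl-1-(2-methylprop-2-enyl)cyclohept-3-en-2-yl]methanol
Conditions: DDQ, CH2Cl2/pH 7 buffer, 0 °C
Reagents that add atoms: none
Why: Oxidative cleavage of the PMB ether by DDQ through the benzylic oxocarbenium ion; the silyl ether and the unactivated alkenes do not react.

Step 19
Reactants: 24 primary alcohol
Product: 25 6-(tert-butyldimethylsilyloxy)-7-isopropyl-4-methyl-1-(2-methylprop-2-enyl)cyclohept-3-ene-2-carbaldehyde
Conditions: Dess–Martin periodinane, NaHCO3, CH2Cl2, 0 °C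
Reagents that add atoms: none
Why: Dess–Martin oxidation under buffered, non-basic conditions to the β,γ-unsaturated aldehyde, which is carried on crude to avoid migration of the C7=C8 bond into conjugation.

Step 20
Reactants: 25 aldehyde
Product: 26 6-(tert-butyldimethylsilyloxy)-2-ethenyl-7-isopropyl-4-methyl-1-(2-methylprop-2-enyl)cyclohept-3-ene
Conditions: Zn, CH2Br2, TiCl4, THF/CH2Cl2, 0 °C → rt
Reagents that add atoms: dibromomethane BrCBr
Why: Takai–Lombardo methylenation; the reagent pre-formed from Zn, CH2Br2 and TiCl4 is not basic and therefore should neither epimerise C8a nor move the β,γ-double bond, as a Wittig ylide could.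

Step 21
Reactants: 26 triene
Product: 27 tert-butyl{[4-isopropyl-2,7-dimethyl-3,3a,4,5,6,8a-hexahydroazulen-5-yl]oxy}dimethylsilane (trans-fused; H-3a α and H-8a β)
Conditions: RuCl2(=CHPh)(H2IMes)(PCy3) (second-generation Grubbs catalyst, 5 mol %), CH2Cl2, 40 °C
Reagents that add atoms: none
Why: Ring-closing olefin metathesis of the vinyl and 2-methylallyl arms closes the five-membered ring as the trisubstituted C1=C2 alkene with loss of ethene; the endocyclic trisubstituted C7=C8 alkene does not take part, and the trans disposition of the two arms gives the trans-fused hydroazulene.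

Step 22
Reactants: 27 silyl ether
Product: 28 4-isopropyl-2,7-dimethyl-3,3a,4,5,6,8a-hexahydroazulen-5-ol
Conditions: Bu4NF, THF, rt → 50 °C
Reagents that add atoms: none
Why: Fluoride cleavage of the secondary silyl ether frees the C5 hydroxyl group that directs the next step.

Step 23
Reactants: 28 dienol
Product: 29 7,8-epoxy-4-isopropyl-2,7-dimethyl-3,3a,4,5,6,7,8,8a-octahydroazulen-5-ol (epoxide α)
Conditions: VO(acac)2 (cat.), t-BuOOH, CH2Cl2, 0 °C → rt
Reagents that add atoms: tert-butyl hydroperoxide CC(C)(C)OO
Why: Hydroxyl-directed epoxidation under vanadium catalysis: the homoallylic C5 alcohol binds the metal and delivers oxygen to the C7=C8 alkene on its own α face, while the remote C1=C2 alkene has no directing group and should not react.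

Step 24
Reactants: 29 epoxy alcohol
Product: 30 4-isopropyl-2,7-dimethyl-3,3a,4,5,6,7,8,8a-octahydroazulene-5,7-diol (both OH α; C7 methyl β)
Conditions: LiAlH4, THF, 0 °C → reflux
Reagents that add atoms: none
Why: Hydride opening of the trisubstituted epoxide by SN2 attack at the less substituted C8 from the β face gives the tertiary C7 alcohol with OH α and methyl β; the C5 alkoxide lies on the same face as the epoxide oxygen and cannot deliver hydride to C7.

Step 25
Reactants: 31 isovanillic acid
Product: 33 3-[(tert-butyldimethylsilyl)oxy]-4-methoxybenzoic acid, via bis-silylated acid 32 (not isolated)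
Conditions: t-BuMe2SiCl, imidazole, DMF, rt; then K2CO3 (cat.), MeOH/H2O, rt
Reagents that add atoms: tert-butyldimethylsilyl chloride CC(C)(C)[Si](C)(C)Cl
Why: Silylation of both the phenol and the carboxylic acid, then mild solvolysis of the labile silyl ester, leaves the phenol protected and the acid free.

Step 26
Reactants: 30 diol; 33 silyl-protected isovanillic acid
Product: 35 7-hydroxy-4-isopropyl-2,7-dimethyl-3,3a,4,5,6,7,8,8a-octahydroazulen-5-yl 3-[(tert-butyldimethylsilyl)oxy]-4-methoxybenzoate, via mixed anhydride 34 (not isolated)
Conditions: 33, 2,4,6-Cl3C6H2COCl, Et3N, toluene, rt; then 30, DMAP, 50 °C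
Reagents that add atoms: none
Why: Yamaguchi esterification through mixed anhydride 34 and DMAP acyl transfer; the secondary C5 alcohol is acylated and the tertiary C7 alcohol is not.

Step 27
Reactants: 35 alkenyl ester
Product: 36 1,2-epoxy-7-hydroxy-4-isopropyl-2,7-dimethyldecahydroazulen-5-yl 3-[(tert-butyldimethylsilyl)oxy]-4-methoxybenzoate (epoxide α)
Conditions: VO(acac)2 (cat.), t-BuOOH, CH2Cl2, rt
Reagents that add atoms: tert-butyl hydroperoxide CC(C)(C)OO
Why: Hydroxyl-directed epoxidation: the C7 alcohol is bishomoallylic to C1=C2 and lies on the α face, from which the C8a–C8 bond also leaves the five-membered ring, so metal-bound peroxide should be delivered to the α face of the only remaining alkene. The cis relation of epoxide and hydroxyl then prevents backside opening by that hydroxyl.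

Step 28
Reactants: 36 silyl-protected target
Product: 37 CNP0106636.1 [1,2-epoxy-7-hydroxy-4-isopropyl-2,7-dimethyldecahydroazulen-5-yl 3-hydroxy-4-methoxybenzoate]
Conditions: Bu4NF, AcOH, THF, 0 °C
Reagents that add atoms: none
Why: Fluoride cleavage of the aryl silyl ether, buffered with acetic acid so that the phenoxide does not attack the ester or the epoxide, gives the target.

## Compound list

1 | (R)-carvone, (5R)-2-methyl-5-(prop-1-en-2-yl)cyclohex-2-en-1-one | CC1=CC[C@H](CC1=O)C(C)=C | starting material
2 | (R)-carvotanacetone, (5R)-2-methyl-5-(propan-2-yl)cyclohex-2-en-1-one | CC1=CC[C@H](CC1=O)C(C)C | intermediate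
3 | (1R,5R)-2-methyl-5-(propan-2-yl)cyclohex-2-en-1-ol, OH cis to isopropyl | CC1=CC[C@H](C[C@H]1O)C(C)C | intermediate
4 | (1R,5R)-2-methyl-5-(propan-2-yl)cyclohex-2-en-1-yl 2,2-dimethylpropanoate | CC1=CC[C@H](C[C@H]1OC(=O)C(C)(C)C)C(C)C | intermediate
5 | (1R,5R)-2-methyl-4-oxo-5-(propan-2-yl)cyclohex-2-en-1-yl 2,2-dimethylpropanoate | CC1=CC(=O)[C@H](C[C@H]1OC(=O)C(C)(C)C)C(C)C | intermediate
6 | (1R,4S,5R)-4-hydroxy-2-methyl-5-(propan-2-yl)cyclohex-2-en-1-yl 2,2-dimethylpropanoate | CC1=C[C@@H](O)[C@H](C[C@H]1OC(=O)C(C)(C)C)C(C)C | intermediate
7 | (1R,4S,5R)-4-[(tert-butyldimethylsilyl)oxy]-2-methyl-5-(propan-2-yl)cyclohex-2-en-1-yl 2,2-dimethylpropanoate | CC1=C[C@@H](O[Si](C)(C)C(C)(C)C)[C@H](C[C@H]1OC(=O)C(C)(C)C)C(C)C | intermediate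
8 | (1R,4S,5R)-4-[(tert-butyldimethylsilyl)oxy]-2-methyl-5-(propan-2-yl)cyclohex-2-en-1-ol | CC1=C[C@@H](O[Si](C)(C)C(C)(C)C)[C@H](C[C@H]1O)C(C)C | intermediate
9 | (4S,5R)-4-[(tert-butyldimethylsilyl)oxy]-2-methyl-5-(propan-2-yl)cyclohex-2-en-1-one | CC1=C[C@@H](O[Si](C)(C)C(C)(C)C)[C@H](CC1=O)C(C)C | intermediate
10 | 3-[(4-methoxybenzyl)oxy]propan-1-ol | OCCCOCc1ccc(OC)cc1 | starting material
11 | 3-[(4-methoxybenzyl)oxy]propanal | O=CCCOCc1ccc(OC)cc1 | intermediate
12 | lithium enolate of 4-(tert-butyldimethylsilyloxy)-5-isopropyl-2-methylcyclohexanone (enolate C3=C7) | [Li+].[O-]C1=C(C)C[C@@H](O[Si](C)(C)C(C)(C)C)[C@@H](C(C)C)C1 | intermediate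
13 | 4-(tert-butyldimethylsilyloxy)-2-{1-hydroxy-3-[(4-methoxybenzyl)oxy]propyl}-5-isopropyl-2-methylcyclohexan-1-one, arm trans to OTBS and isopropyl, carbinol epimers | O=C1C[C@H](C(C)C)[C@H](O[Si](C)(C)C(C)(C)C)C[C@@]1(C)C(O)CCOCc2ccc(OC)cc2 | intermediate
14 | 5-(tert-butyldimethylsilyloxy)-7-{1-hydroxy-3-[(4-methoxybenzyl)oxy]propyl}-4-isopropyl-7-methyloxepan-2-one | O=C1C[C@H](C(C)C)[C@H](O[Si](C)(C)C(C)(C)C)C[C@@](C)(C(O)CCOCc2ccc(OC)cc2)O1 | intermediate
15 | 5-(tert-butyldimethylsilyloxy)-4-isopropyl-7-[(E)-3-(4-methoxybenzyloxy)prop-1-enyl]-7-methyloxepan-2-one | O=C1C[C@H](C(C)C)[C@H](O[Si](C)(C)C(C)(C)C)C[C@@](C)(/C=C/COCc2ccc(OC)cc2)O1 | intermediate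
16 | trimethylsilyl ketene acetal of 15 (2-trimethylsilyloxy-4,5,6,7-tetrahydrooxepine) | C[Si](C)(C)OC1=C[C@H](C(C)C)[C@H](O[Si](C)(C)C(C)(C)C)C[C@@](C)(/C=C/COCc2ccc(OC)cc2)O1 | intermediate
17 | trimethylsilyl ester of acid 18 | C[Si](C)(C)OC(=O)[C@@H]1[C@H](C(C)C)[C@H](O[Si](C)(C)C(C)(C)C)CC(C)=C[C@@H]1COCc2ccc(OC)cc2 | intermediate
18 | 6-(tert-butyldimethylsilyloxy)-7-isopropyl-2-[(4-methoxybenzyloxy)methyl]-4-methylcyclohept-3-ene-1-carboxylic acid, CO2H cis to the C8a arm | OC(=O)[C@@H]1[C@H](C(C)C)[C@H](O[Si](C)(C)C(C)(C)C)CC(C)=C[C@@H]1COCc2ccc(OC)cc2 | intermediate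
19 | methyl ester of 18 (cis) | COC(=O)[C@@H]1[C@H](C(C)C)[C@H](O[Si](C)(C)C(C)(C)C)CC(C)=C[C@@H]1COCc2ccc(OC)cc2 | intermediate
20 | methyl 6-(tert-butyldimethylsilyloxy)-7-isopropyl-2-[(4-methoxybenzyloxy)methyl]-4-methylcyclohept-3-ene-1-carboxylate, C3a epimer of 19 (H-3a α, H-8a β) | COC(=O)[C@H]1[C@H](C(C)C)[C@H](O[Si](C)(C)C(C)(C)C)CC(C)=C[C@@H]1COCc2ccc(OC)cc2 | intermediate
21 | {6-(tert-butyldimethylsilyloxy)-7-isopropyl-2-[(4-methoxybenzyloxy)methyl]-4-methylcyclohept-3-en-1-yl}methanol | OC[C@H]1[C@H](C(C)C)[C@H](O[Si](C)(C)C(C)(C)C)CC(C)=C[C@@H]1COCc2ccc(OC)cc2 | intermediate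
22 | 6-(tert-butyldimethylsilyloxy)-1-(iodomethyl)-7-isopropyl-2-[(4-methoxybenzyloxy)methyl]-4-methylcyclohept-3-ene | IC[C@H]1[C@H](C(C)C)[C@H](O[Si](C)(C)C(C)(C)C)CC(C)=C[C@@H]1COCc2ccc(OC)cc2 | intermediate
23 | 6-(tert-butyldimethylsilyloxy)-7-isopropyl-2-[(4-methoxybenzyloxy)methyl]-4-methyl-1-(2-methylprop-2-enyl)cyclohept-3-ene | C=C(C)C[C@H]1[C@H](C(C)C)[C@H](O[Si](C)(C)C(C)(C)C)CC(C)=C[C@@H]1COCc2ccc(OC)cc2 | intermediate
24 | [6-(tert-butyldimethylsilyloxy)-7-isopropyl-4-methyl-1-(2-methylprop-2-enyl)cyclohept-3-en-2-yl]methanol | C=C(C)C[C@H]1[C@H](C(C)C)[C@H](O[Si](C)(C)C(C)(C)C)CC(C)=C[C@@H]1CO | intermediate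
25 | 6-(tert-butyldimethylsilyloxy)-7-isopropyl-4-methyl-1-(2-methylprop-2-enyl)cyclohept-3-ene-2-carbaldehyde | C=C(C)C[C@H]1[C@H](C(C)C)[C@H](O[Si](C)(C)C(C)(C)C)CC(C)=C[C@@H]1C=O | intermediate
26 | 6-(tert-butyldimethylsilyloxy)-2-ethenyl-7-isopropyl-4-methyl-1-(2-methylprop-2-enyl)cyclohept-3-ene | C=C(C)C[C@H]1[C@H](C(C)C)[C@H](O[Si](C)(C)C(C)(C)C)CC(C)=C[C@@H]1C=C | intermediate
27 | tert-butyl{[4-isopropyl-2,7-dimethyl-3,3a,4,5,6,8a-hexahydroazulen-5-yl]oxy}dimethylsilane, trans-fused | CC(C)(C)[Si](C)(C)O[C@@H]1CC(C)=C[C@H]2[C@@H](CC(C)=C2)[C@@H]1C(C)C | intermediate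
28 | 4-isopropyl-2,7-dimethyl-3,3a,4,5,6,8a-hexahydroazulen-5-ol | O[C@@H]1CC(C)=C[C@H]2[C@@H](CC(C)=C2)[C@@H]1C(C)C | intermediate
29 | 7,8-epoxy-4-isopropyl-2,7-dimethyl-3,3a,4,5,6,7,8,8a-octahydroazulen-5-ol, α-epoxide | O[C@@H]1C[C@]3(C)O[C@@H]3[C@H]2[C@@H](CC(C)=C2)[C@@H]1C(C)C | intermediate
30 | 4-isopropyl-2,7-dimethyl-3,3a,4,5,6,7,8,8a-octahydroazulene-5,7-diol | O[C@@H]1C[C@](C)(O)C[C@H]2[C@@H](CC(C)=C2)[C@@H]1C(C)C | intermediate
31 | isovanillic acid, 3-hydroxy-4-methoxybenzoic acid | COc1ccc(C(=O)O)cc1O | starting material
32 | tert-butyldimethylsilyl 3-[(tert-butyldimethylsilyl)oxy]-4-methoxybenzoate | COc1ccc(C(=O)O[Si](C)(C)C(C)(C)C)cc1O[Si](C)(C)C(C)(C)C | intermediate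
33 | 3-[(tert-butyldimethylsilyl)oxy]-4-methoxybenzoic acid | COc1ccc(C(=O)O)cc1O[Si](C)(C)C(C)(C)C | intermediate
34 | 3-[(tert-butyldimethylsilyl)oxy]-4-methoxybenzoic 2,4,6-trichlorobenzoic anhydride | COc1ccc(C(=O)OC(=O)c2c(Cl)cc(Cl)cc2Cl)cc1O[Si](C)(C)C(C)(C)C | intermediate
35 | 7-hydroxy-4-isopropyl-2,7-dimethyl-3,3a,4,5,6,7,8,8a-octahydroazulen-5-yl 3-[(tert-butyldimethylsilyl)oxy]-4-methoxybenzoate | COc1ccc(C(=O)O[C@@H]2C[C@](C)(O)C[C@H]3[C@@H](CC(C)=C3)[C@@H]2C(C)C)cc1O[Si](C)(C)C(C)(C)C | intermediate
36 | 1,2-epoxy-7-hydroxy-4-isopropyl-2,7-dimethyldecahydroazulen-5-yl 3-[(tert-butyldimethylsilyl)oxy]-4-methoxybenzoate | COc1ccc(C(=O)O[C@@H]2C[C@](C)(O)C[C@H]3[C@@H](C[C@@]4(C)O[C@@H]34)[C@@H]2C(C)C)cc1O[Si](C)(C)C(C)(C)C | intermediate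
37 | CNP0106636.1, 1,2-epoxy-7-hydroxy-4-isopropyl-2,7-dimethyldecahydroazulen-5-yl 3-hydroxy-4-methoxybenzoate | COc1ccc(C(=O)O[C@@H]2C[C@](C)(O)C[C@H]3[C@@H](C[C@@]4(C)O[C@@H]34)[C@@H]2C(C)C)cc1O | target

## Step count and least certain steps

Total: 28 steps. Longest linear sequence: 26 steps from (R)-carvone (steps 1–8, 10–24, 26–28). Steps 9 and 25 are one-step branches.

**Step 13 (key step).** The most likely failure is ring opening or C-silylation of the hindered lactone enolate before the ketene acetal forms cleanly. If the boat transition state needs long heating, heterolysis of the tertiary allylic C7–O bond followed by proton loss may also compete. The fallback is a sulfur variant of the same [3,3] shift that needs neither O-silylation nor high temperature. Lactone 15 is thionated with Lawesson's reagent to 5-(tert-butyldimethylsilyloxy)-4-isopropyl-7-[(E)-3-(4-methoxybenzyloxy)prop-1-enyl]-7-methyloxepane-2-thione F1. The more acidic thionolactone is deprotonated with KN(SiMe3)2 and methylated on sulfur with MeI to the ketene S,O-acetal F2. This should rearrange on warming to the S-methyl thioester of acid 18, F3. NaOMe in MeOH then converts F3 into the methyl ester and equilibrates C3a, so the sequence returns to the route at 20.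

**Step 10.** Hydride may be delivered to the carbonyl carbon instead of C6, because the γ-silyloxy group crowds the β-position. The hindered aldolate may also revert by retro-aldol cleavage on warming, and facial selectivity may be eroded if the enolate reacts through the half-chair with an equatorial silyloxy group. The fallback sets out from 9: copper hydride-catalysed conjugate hydrosilylation ([(Ph3P)CuH]6 cat., PhMe2SiH) gives the isolable dimethylphenylsilyl enol ether F4. F4 is added to 11 in a Mukaiyama aldol reaction (BF3·OEt2, CH2Cl2, −78 °C) and returns to 13. The same axial silyloxy group controls the face in the open transition state.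

**Step 12.** Acyl transfer from the tertiary to the neighbouring secondary oxygen, or participation of the lactone during activation of the alcohol, may divert the dehydration, and (E)-selectivity may be incomplete. The fallback inverts the order. Aldol 13 is dehydrated first (Burgess reagent) to 4-(tert-butyldimethylsilyloxy)-5-isopropyl-2-[(E)-3-(4-methoxybenzyloxy)prop-1-enyl]-2-methylcyclohexan-1-one F5. Oxygen is then inserted with an oxidant that spares alkenes (Me3SiOOSiMe3, cat. Me3SiOSO2CF3, CH2Cl2, −40 °C), which returns to 15.

**Step 19 (with step 20).** The C7=C8 bond of the β,γ-unsaturated aldehyde 25 may migrate into conjugation, with loss of the C8a stereocentre, during oxidation or methylenation. The fallback avoids the aldehyde and sets out from 24. A Mitsunobu reaction with 1-phenyl-1H-tetrazole-5-thiol gives the sulfide F6. (NH4)6Mo7O24/H2O2 oxidises it to the sulfone F7. Deprotonation with KN(SiMe3)2 and addition of formaldehyde (Julia–Kocienski methylenation) give triene 26.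

**Step 27.** Facial selectivity may be poor: the tertiary, bishomoallylic hydroxyl may bind vanadium too weakly to outrun undirected attack on the less hindered β face. The fallback replaces substrate direction by reagent control. Alkene 35 is epoxidised with a chiral dioxirane (Shi epoxidation: fructose-derived ketone or its enantiomer, KHSO5, buffered), with the catalyst enantiomer chosen to match the α face. This gives 36 directly; no new compound arises on this path, which the entry F0 records.

## Further compounds

F1 | step 13 | 5-(tert-butyldimethylsilyloxy)-4-isopropyl-7-[(E)-3-(4-methoxybenzyloxy)prop-1-enyl]-7-methyloxepane-2-thione | S=C1C[C@H](C(C)C)[C@H](O[Si](C)(C)C(C)(C)C)C[C@@](C)(/C=C/COCc2ccc(OC)cc2)O1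
F2 | step 13 | ketene S,O-acetal, 2-(methylsulfanyl)-4,5,6,7-tetrahydrooxepine derived from F1 | CSC1=C[C@H](C(C)C)[C@H](O[Si](C)(C)C(C)(C)C)C[C@@](C)(/C=C/COCc2ccc(OC)cc2)O1
F3 | step 13 | S-methyl 6-(tert-butyldimethylsilyloxy)-7-isopropyl-2-[(4-methoxybenzyloxy)methyl]-4-methylcyclohept-3-ene-1-carbothioate (cis) | CSC(=O)[C@@H]1[C@H](C(C)C)[C@H](O[Si](C)(C)C(C)(C)C)CC(C)=C[C@@H]1COCc2ccc(OC)cc2
F4 | step 10 | dimethylphenylsilyl enol ether of 4-(tert-butyldimethylsilyloxy)-5-isopropyl-2-methylcyclohexanone | C[Si](C)(c1ccccc1)OC1=C(C)C[C@@H](O[Si](C)(C)C(C)(C)C)[C@@H](C(C)C)C1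
F5 | step 12 | 4-(tert-butyldimethylsilyloxy)-5-isopropyl-2-[(E)-3-(4-methoxybenzyloxy)prop-1-enyl]-2-methylcyclohexan-1-one | O=C1C[C@H](C(C)C)[C@H](O[Si](C)(C)C(C)(C)C)C[C@@]1(C)/C=C/COCc2ccc(OC)cc2
F6 | step 19 | 5-({[6-(tert-butyldimethylsilyloxy)-7-isopropyl-4-methyl-1-(2-methylprop-2-enyl)cyclohept-3-en-2-yl]methyl}sulfanyl)-1-phenyl-1H-tetrazole | C=C(C)C[C@H]1[C@H](C(C)C)[C@H](O[Si](C)(C)C(C)(C)C)CC(C)=C[C@@H]1CSc2nnnn2-c2ccccc2
F7 | step 19 | 5-({[6-(tert-butyldimethylsilyloxy)-7-isopropyl-4-methyl-1-(2-methylprop-2-enyl)cyclohept-3-en-2-yl]methyl}sulfonyl)-1-phenyl-1H-tetrazole | C=C(C)C[C@H]1[C@H](C(C)C)[C@H](O[Si](C)(C)C(C)(C)C)CC(C)=C[C@@H]1CS(=O)(=O)c2nnnn2-c2ccccc2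
F0 | step 27 | none | none
A1 | alternative 1 | 1-chloro-4-methylpentan-2-one | CC(C)CC(=O)CCl
A2 | alternative 1 | 7-[2-(triethylsilyloxy)prop-1-enyl]-1,4-dioxaspiro[4.4]non-7-ene | CC(O[Si](CC)(CC)CC)=CC1=CCC2(C1)OCCO2
A3 | alternative 1 | (4+3) adduct, 4-isopropyl-7-methyl-7-(triethylsilyloxy)-hexahydroazulen-5-one 2-ethylene ketal with a C8=C8a alkene | O=C1C[C@](C)(O[Si](CC)(CC)CC)C=C2CC3(C[C@H]2[C@@H]1C(C)C)OCCO3
A4 | alternative 2 | 4-(tert-butyldimethylsilyloxy)-6-methyl-3-(propan-2-yl)-6-(triethylsilyloxy)nona-1,2-dien-8-yne | C#CC[C@@](C)(O[Si](CC)(CC)CC)C[C@@H](O[Si](C)(C)C(C)(C)C)C(C(C)C)=C=C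
A5 | alternative 2 | 5-(tert-butyldimethylsilyloxy)-4-isopropyl-7-methyl-7-(triethylsilyloxy)-5,6,7,8-tetrahydroazulen-2(3H)-one | O=C1C=C2C[C@@](C)(O[Si](CC)(CC)CC)C[C@@H](O[Si](C)(C)C(C)(C)C)C(C(C)C)=C2C1
A6 | alternative 3 | 3-methyl-2-[4-methyl-2-(2-methylprop-2-enyl)cyclopent-3-en-1-yl]butanal | C=C(C)C[C@@H]1C=C(C)C[C@H]1[C@@H](C=O)C(C)C
A7 | alternative 3 | 4-isopropyl-2-methyl-7-methylene-3,3a,4,5,6,7,8,8a-octahydroazulen-5-ol | O[C@@H]1CC(=C)C[C@H]2[C@@H](CC(C)=C2)[C@@H]1C(C)C
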